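**Plan**
1. The last cut removes the six O-alkyl groups (five methyl, one ethyl) from a fully protected biflavone.
2. Ring C of unit 2 (the flavone joined through C8; unit 1 is the flavone joined through C3) is cut at C4–C4a and O1–C2, leaving a lone phenol on C8a and an arylpropiolate ester.
3. Ring A of unit 2 is cut at C8–C8a, C6–C7 and C4a–C8a. Its biaryl carbon C8 sits between the oxygen-bearing carbons C7 and C8a, with C5 oxygenated as well; this 2-substituted phloroglucinol array maps onto an ynol ether (C8, C7) and a four-carbon alkoxy vinylketene (C8a, C4a, C5, C6).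
4. The ynol ether is cut at its sp–sp2 bond to C3 of unit 1, and the resulting 3-iodoflavone at O1–C2 and at the acyl–alkyne bond.
5. Forward order: ynone, ring C of unit 1, alkynyl ether on C3, ring A of unit 2, ring C of unit 2, hexaphenol; ring A of unit 1 and both rings B are bought.
6. Stereochemistry: the target has no stereocentre and its 3–8 axis carries no descriptor, so nothing has to be set.

Key step: step 4

Remark: the arylpropiolate ester of step 5 is taken as a purchased compound, and a Z/E mixture from step 5 would be carried on because the acid of step 7 can interconvert the isomers; the Z isomer is drawn.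

**Step 1**
Reactants: 1 2,4,6-trimethoxybenzoyl chloride; 2 1-ethynyl-4-methoxybenzene (4-ethynylanisole)
Product: 3 3-(4-methoxyphenyl)-1-(2,4,6-trimethoxyphenyl)prop-2-yn-1-one
Conditions: PdCl2(PPh3)2 (2 mol %), CuI (4 mol %), Et3N (1.5 equiv), THF, 25 °C
Reagents that add atoms: none
Why: Acyl Sonogashira coupling, in which oxidative addition of the aroyl chloride to zerovalent palladium and transfer of the copper acetylide should give the ynone at room temperature, too cold for the hindered acyl palladium species to lose CO.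

**Step 2**
Reactants: 3 3-(4-methoxyphenyl)-1-(2,4,6-trimethoxyphenyl)prop-2-yn-1-one
Product: 5 3-iodo-5,7-dimethoxy-2-(4-methoxyphenyl)-4H-chromen-4-one, via O-methyloxonium chloride 4 (not isolated)
Conditions: ICl (1.2 equiv), CH2Cl2, −78 → 25 °C; aqueous Na2S2O3
Reagents that add atoms: iodine monochloride, ICl
Why: Electrophilic iodocyclization of an ortho-methoxyaryl ynone, in which ICl activates the alkyne, the methoxy oxygen closes ring C of unit 1 in the 6-endo mode to give oxonium ion 4, and chloride removes its methyl group, a sequence expected to outrun iodination of the acyl-deactivated arene rings at low temperature.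

**Step 3**
Reactants: 5 3-iodo-5,7-dimethoxy-2-(4-methoxyphenyl)-4H-chromen-4-one; 6 2-chloro-1,1-dimethoxyethane (chloroacetaldehyde dimethyl acetal)
Product: 9 3-(methoxyethynyl)-5,7-dimethoxy-2-(4-methoxyphenyl)-4H-chromen-4-one, via lithium methoxyacetylide 7 (not isolated), via chloro(methoxyethynyl)zinc 8 (not isolated)
Conditions: 6 (2 equiv), LiNEt2 (6 equiv, from n-BuLi and Et2NH), THF, −78 → 0 °C; ZnCl2 (4 equiv), 0 °C; then 5, Pd(PPh3)4 (5 mol %), 25–40 °C; pH 8 work-up, Et3N-deactivated silica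
Reagents that add atoms: none
Why: Negishi coupling of an alkoxyethynylzinc chloride with an sp2 iodide, the acetylide arising from the acetal by two eliminations and one deprotonation, and the mild zinc reagent not expected to add to the chromone carbonyl.

**Step 4**
Reactants: 9 3-(methoxyethynyl)-5,7-dimethoxy-2-(4-methoxyphenyl)-4H-chromen-4-one; 10 3-ethoxycyclobut-2-en-1-one
Product: 15 3-(4-ethoxy-2-hydroxy-6-methoxyphenyl)-5,7-dimethoxy-2-(4-methoxyphenyl)-4H-chromen-4-one, via vinylketene 11 (not isolated), via vinylcyclobutenone 12 (not isolated), via dienylketene 13 (not isolated), via cyclohexadienone 14 (not isolated)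
Conditions: 10 (2.5 equiv, in portions), toluene (1 M), 80 → 110 °C, sealed tube, argon; then K2CO3, MeOH, 25 °C
Reagents that add atoms: none
Why: This is a Danheiser benzannulation, the closest known reaction type being the synthesis of resorcinol monoethers from cyclobutenones and 1-alkoxyalkynes. Heat opens 10 (4π) to vinylketene 11, whose ketene C=C adds [2+2] to the ynol ether of 9 to give 12, 12 opens (4π) to dienylketene 13, 13 closes to dienone 14, and 14 tautomerizes to phenol 15. Ring A of unit 2, the only ring that persists, is closed by a thermal 6π electrocyclization that forms C4a–C8a, after C8–C8a and C6–C7 were formed in the [2+2] step. No stereocentre is created, the one in 12 being erased on ring opening. The step needs one regiochemical outcome, bonding of the alkyne carbon that carries unit 1 to the ketene carbonyl carbon so that the free hydroxyl ends on C8a beside the biaryl bond, and the polarity of the ynol ether (nucleophilic at the carbon away from oxygen) paired with the electrophilic ketene carbon should secure it. A methyl ynol ether has no β-hydrogen for retro-ene loss of an alkene at these temperatures, the hindered biaryl bond is already in place as an sp–sp2 bond, and the K2CO3/MeOH treatment returns any phenol that excess 11 has acylated.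

**Step 5**
Reactants: 15 3-(4-ethoxy-2-hydroxy-6-methoxyphenyl)-5,7-dimethoxy-2-(4-methoxyphenyl)-4H-chromen-4-one; 16 ethyl 3-(4-methoxyphenyl)prop-2-ynoate
Product: 17 ethyl (2Z)-3-{5-ethoxy-3-methoxy-2-[5,7-dimethoxy-2-(4-methoxyphenyl)-4-oxo-4H-chromen-3-yl]phenoxy}-3-(4-methoxyphenyl)prop-2-enoate
Conditions: 16 (1.5 equiv), Cs2CO3 (0.5 equiv), DMF, 80 °C
Reagents that add atoms: none
Why: Base-catalysed oxa-Michael addition of a phenoxide to an arylpropiolate ester, the first stage of the classical flavone synthesis from aryloxycinnamic acids, with anti addition favouring the Z adduct and the phenol being the only nucleophilic site of 15 under carbonate.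

**Step 6**
Reactants: 17 ethyl (2Z)-3-{5-ethoxy-3-methoxy-2-[5,7-dimethoxy-2-(4-methoxyphenyl)-4-oxo-4H-chromen-3-yl]phenoxy}-3-(4-methoxyphenyl)prop-2-enoate
Product: 18 (2Z)-3-{5-ethoxy-3-methoxy-2-[5,7-dimethoxy-2-(4-methoxyphenyl)-4-oxo-4H-chromen-3-yl]phenoxy}-3-(4-methoxyphenyl)prop-2-enoic acid
Conditions: LiOH·H2O (3 equiv), THF/MeOH/H2O, 25 °C; 1 M HCl to pH 3
Reagents that add atoms: lithium hydroxide, [Li+].[OH-]
Why: Ester saponification under conditions mild enough that the chromone ring and the aryl vinyl ether should remain intact.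

**Step 7**
Reactants: 18 (2Z)-3-{5-ethoxy-3-methoxy-2-[5,7-dimethoxy-2-(4-methoxyphenyl)-4-oxo-4H-chromen-3-yl]phenoxy}-3-(4-methoxyphenyl)prop-2-enoic acid
Product: 19 5-ethoxy-7-methoxy-2-(4-methoxyphenyl)-8-[5,7-dimethoxy-2-(4-methoxyphenyl)-4-oxo-4H-chromen-3-yl]-4H-chromen-4-one
Conditions: P2O5/CH3SO3H (1:10 w/w), 50–60 °C; ice water
Reagents that add atoms: none
Why: Intramolecular Friedel–Crafts acylation, in which the activated acid attacks the only free position ortho to the aryloxy oxygen (C4a, also ortho to the ethoxy and para to the methoxy group) and so closes ring C of unit 2 without a regiochemical choice.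

**Step 8**
Reactants: 19 5-ethoxy-7-methoxy-2-(4-methoxyphenyl)-8-[5,7-dimethoxy-2-(4-methoxyphenyl)-4-oxo-4H-chromen-3-yl]-4H-chromen-4-one
Product: 20 3,8'-biapigenin, 5,7-dihydroxy-2-(4-hydroxyphenyl)-8-[5,7-dihydroxy-2-(4-hydroxyphenyl)-4-oxo-4H-chromen-3-yl]-4H-chromen-4-one
Conditions: BBr3 (20 equiv), CH2Cl2, −78 → 25 °C (40 °C if needed); MeOH, then H2O
Reagents that add atoms: none
Why: Exhaustive BBr3 ether cleavage, which should remove the five methyl groups and the ethyl group as alkyl bromides (the two ethers peri to the carbonyl groups first, through chelation) under aprotic conditions that avoid the pyranone ring opening behind a Wessely–Moser shift of the C8-linked unit to the C6-linked one.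

**Compound list**
1 | 2,4,6-trimethoxybenzoyl chloride | COc1cc(OC)c(C(Cl)=O)c(OC)c1 | starting material
2 | 1-ethynyl-4-methoxybenzene | COc1ccc(C#C)cc1 | starting material
3 | 3-(4-methoxyphenyl)-1-(2,4,6-trimethoxyphenyl)prop-2-yn-1-one | COc1ccc(C#CC(=O)c2c(OC)cc(OC)cc2OC)cc1 | intermediate
4 | 3-iodo-5,7-dimethoxy-2-(4-methoxyphenyl)-1-methyl-4-oxo-4H-chromen-1-ium chloride | C[O+]1C(c2ccc(OC)cc2)=C(I)C(=O)c2c(OC)cc(OC)cc21.[Cl-] | intermediate (not isolated, step 2)
5 | 3-iodo-5,7-dimethoxy-2-(4-methoxyphenyl)-4H-chromen-4-one | COc1ccc(-c2oc3cc(OC)cc(OC)c3c(=O)c2I)cc1 | intermediate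
6 | 2-chloro-1,1-dimethoxyethane | COC(CCl)OC | starting material
7 | lithium methoxyacetylide, LiC≡COMe | COC#C[Li] | intermediate (not isolated, step 3)
8 | chloro(methoxyethynyl)zinc, MeOC≡CZnCl | COC#C[Zn]Cl | intermediate (not isolated, step 3)
9 | 3-(methoxyethynyl)-5,7-dimethoxy-2-(4-methoxyphenyl)-4H-chromen-4-one | COC#Cc1c(-c2ccc(OC)cc2)oc2cc(OC)cc(OC)c2c1=O | intermediate
10 | 3-ethoxycyclobut-2-en-1-one | CCOC1=CC(=O)C1 | starting material
11 | 3-ethoxybuta-1,3-dien-1-one | CCOC(=C)C=C=O | intermediate (not isolated, step 4)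
12 | 2-[5,7-dimethoxy-2-(4-methoxyphenyl)-4-oxo-4H-chromen-3-yl]-4-(1-ethoxyethenyl)-3-methoxycyclobut-2-en-1-one (racemic) | CCOC(=C)C1C(=O)C(c2c(-c3ccc(OC)cc3)oc3cc(OC)cc(OC)c3c2=O)=C1OC | intermediate (not isolated, step 4)
13 | (3E)-2-[5,7-dimethoxy-2-(4-methoxyphenyl)-4-oxo-4H-chromen-3-yl]-5-ethoxy-3-methoxyhexa-1,3,5-trien-1-one | CCOC(=C)/C=C(OC)\C(=C=O)c1c(-c2ccc(OC)cc2)oc2cc(OC)cc(OC)c2c1=O | intermediate (not isolated, step 4)
14 | 2-[5,7-dimethoxy-2-(4-methoxyphenyl)-4-oxo-4H-chromen-3-yl]-5-ethoxy-3-methoxycyclohexa-2,4-dien-1-one | CCOC1=CC(OC)=C(c2c(-c3ccc(OC)cc3)oc3cc(OC)cc(OC)c3c2=O)C(=O)C1 | intermediate (not isolated, step 4)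
15 | 3-(4-ethoxy-2-hydroxy-6-methoxyphenyl)-5,7-dimethoxy-2-(4-methoxyphenyl)-4H-chromen-4-one | COc1cc(OCC)cc(O)c1-c1c(-c2ccc(OC)cc2)oc2cc(OC)cc(OC)c2c1=O | intermediate
16 | ethyl 3-(4-methoxyphenyl)prop-2-ynoate | CCOC(=O)C#Cc1ccc(OC)cc1 | starting material
17 | ethyl (2Z)-3-{5-ethoxy-3-methoxy-2-[5,7-dimethoxy-2-(4-methoxyphenyl)-4-oxo-4H-chromen-3-yl]phenoxy}-3-(4-methoxyphenyl)prop-2-enoate | CCOC(=O)/C=C(\Oc1cc(OCC)cc(OC)c1-c1c(-c2ccc(OC)cc2)oc2cc(OC)cc(OC)c2c1=O)c1ccc(OC)cc1 | intermediate
18 | (2Z)-3-{5-ethoxy-3-methoxy-2-[5,7-dimethoxy-2-(4-methoxyphenyl)-4-oxo-4H-chromen-3-yl]phenoxy}-3-(4-methoxyphenyl)prop-2-enoic acid | OC(=O)/C=C(\Oc1cc(OCC)cc(OC)c1-c1c(-c2ccc(OC)cc2)oc2cc(OC)cc(OC)c2c1=O)c1ccc(OC)cc1 | intermediate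
19 | 5-ethoxy-7-methoxy-2-(4-methoxyphenyl)-8-[5,7-dimethoxy-2-(4-methoxyphenyl)-4-oxo-4H-chromen-3-yl]-4H-chromen-4-one | CCOc1cc(OC)c(-c2c(-c3ccc(OC)cc3)oc3cc(OC)cc(OC)c3c2=O)c2oc(-c3ccc(OC)cc3)cc(=O)c12 | intermediate
20 | 3,8'-biapigenin | O=c1c(-c2c(O)cc(O)c3c(=O)cc(-c4ccc(O)cc4)oc23)c(-c2ccc(O)cc2)oc2cc(O)cc(O)c12 | target

**Step count**
Total: 8 steps. Longest linear sequence: 8 steps (1 → 3 → 5 → 9 → 15 → 17 → 18 → 19 → 20); the zinc reagent of step 3 is made in the same flask.

**Steps most likely to fail**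

1. Step 4. The vinylogous-ester cyclobutenone may open only at temperatures at which its vinylketene is lost to dimerization, and the aryl-conjugated ynol ether may add too slowly or be hydrated by traces of acid, so that the cascade stalls before the electrocyclization. Fallback, from 5 back to the route at 20: purchased 5,7-dimethoxy-2-(4-methoxyphenyl)-4H-chromen-4-one is iodinated at C8 (N-iodosuccinimide, CF3CO2H, CH3CN) to give 8-iodo-5,7-dimethoxy-2-(4-methoxyphenyl)-4H-chromen-4-one F1. Miyaura borylation (B2pin2, PdCl2(dppf), KOAc, dioxane, 90 °C) should convert it into 5,7-dimethoxy-2-(4-methoxyphenyl)-8-(4,4,5,5-tetramethyl-1,3,2-dioxaborolan-2-yl)-4H-chromen-4-one F2. Suzuki–Miyaura coupling of this boronate with 5 (Pd(OAc)2, SPhos, K3PO4, toluene/H2O, 100 °C) should give 5,7-dimethoxy-2-(4-methoxyphenyl)-8-[5,7-dimethoxy-2-(4-methoxyphenyl)-4-oxo-4H-chromen-3-yl]-4H-chromen-4-one F3, and BBr3 as in step 8 then gives 20. Ring A of unit 2 is then bought, and the hindered biaryl bond is made by cross-coupling two intact flavones instead of by benzannulation.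

2. Step 3. Incomplete formation of the acetylide from the acetal, slow coupling in the presence of amine and alkoxide, and hydration of the ynol ether during work-up or chromatography. Fallback, from 5 and 6 back to the route at 9: the acetylide 7 is quenched with Bu3SnCl and the product distilled to give tributyl(methoxyethynyl)stannane F4, a storable reagent. Stille coupling of this stannane with 5 (PdCl2(PPh3)2, Et4NCl, DMF, 25–50 °C) runs without base, amine or zinc halide, and 9 is isolated by filtration through basic alumina. The alkynyl donor is thus made, purified and assayed apart from the coupling, which changes from an in-situ zinc reagent to a neutral tin reagent; the disconnection itself is unchanged.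

3. Step 5. Slow conjugate addition of the hindered phenoxide to an alkynoate that is deactivated by its methoxyphenyl group, with loss of material by reversal or hydrolysis on prolonged heating. Fallback, from 15 back to the route at 19: C-acetylation next to the hydroxyl (Ac2O, BF3·OEt2, 70 °C; Friedel–Crafts acylation held ortho by boron chelation) gives 3-(3-acetyl-4-ethoxy-2-hydroxy-6-methoxyphenyl)-5,7-dimethoxy-2-(4-methoxyphenyl)-4H-chromen-4-one F5. Its dianion (LiN(SiMe3)2, THF, −78 °C) is acylated with 4-methoxybenzoyl chloride to give 1-{6-ethoxy-2-hydroxy-4-methoxy-3-[5,7-dimethoxy-2-(4-methoxyphenyl)-4-oxo-4H-chromen-3-yl]phenyl}-3-(4-methoxyphenyl)propane-1,3-dione F6, the diketone of a Baker–Venkataraman sequence. Acid-catalysed cyclodehydration (H2SO4, AcOH, 95 °C) closes ring C of unit 2 to 19, so steps 6 and 7 are not needed.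

**Further compounds**
F1 | step 4 | 8-iodo-5,7-dimethoxy-2-(4-methoxyphenyl)-4H-chromen-4-one | COc1ccc(-c2cc(=O)c3c(OC)cc(OC)c(I)c3o2)cc1
F2 | step 4 | 5,7-dimethoxy-2-(4-methoxyphenyl)-8-(4,4,5,5-tetramethyl-1,3,2-dioxaborolan-2-yl)-4H-chromen-4-one | COc1ccc(-c2cc(=O)c3c(OC)cc(OC)c(B4OC(C)(C)C(C)(C)O4)c3o2)cc1
F3 | step 4 | 5,7-dimethoxy-2-(4-methoxyphenyl)-8-[5,7-dimethoxy-2-(4-methoxyphenyl)-4-oxo-4H-chromen-3-yl]-4H-chromen-4-one | COc1cc(OC)c(-c2c(-c3ccc(OC)cc3)oc3cc(OC)cc(OC)c3c2=O)c2oc(-c3ccc(OC)cc3)cc(=O)c12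
F4 | step 3 | tributyl(methoxyethynyl)stannane | CCCC[Sn](CCCC)(CCCC)C#COC
F5 | step 5 | 3-(3-acetyl-4-ethoxy-2-hydroxy-6-methoxyphenyl)-5,7-dimethoxy-2-(4-methoxyphenyl)-4H-chromen-4-one | CCOc1cc(OC)c(-c2c(-c3ccc(OC)cc3)oc3cc(OC)cc(OC)c3c2=O)c(O)c1C(C)=O
F6 | step 5 | 1-{6-ethoxy-2-hydroxy-4-methoxy-3-[5,7-dimethoxy-2-(4-methoxyphenyl)-4-oxo-4H-chromen-3-yl]phenyl}-3-(4-methoxyphenyl)propane-1,3-dione | CCOc1cc(OC)c(-c2c(-c3ccc(OC)cc3)oc3cc(OC)cc(OC)c3c2=O)c(O)c1C(=O)CC(=O)c1ccc(OC)cc1
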